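Readings and results were computed for an exercise, and the scatter is random.

Which species leads at the end of teal and of red, and by how much?

the same everywhere: starting material 0.20 M; added ligand 13 mM
- maple: coupling partner 0.74 equiv; free catalyst 7.3 mol%; temperature 98 °C; run made earlier
- birch: coupling partner 1.7 equiv; free catalyst 7.3 mol%; temperature 114 °C; run made earlier
- larch: coupling partner 1.1 equiv; free catalyst 15 mol%; temperature 98 °C; run made earlier
- teal: coupling partner 1.10 equiv; free catalyst 7.3 mol%; temperature 100 °C; time 1.5 h
- red: coupling partner 1.10 equiv; free catalyst 7.3 mol%; temperature 110 °C; time 1.5 h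

| run | time / min | catalyst intermediate A / % | product / % | catalyst intermediate B / % | starting material / % |
|---|---|---|---|---|---|
| maple | 8.00 | 6.4 | 17.0 | 1.0 | 74.9 |
| maple | 15.0 | 7.0 | 25.3 | 0.2 | 67.6 |
| maple | 25.0 | 8.2 | 31.4 | 0.8 | 61.0 |
| maple | 40.0 | 7.3 | 34.9 | 0.1 | 57.9 |
| maple | 60.0 | 7.1 | 36.4 | 0.4 | 56.5 |
| maple | 120 | 7.3 | 36.4 | 0.7 | 55.8 |
| birch | 4.00 | 6.2 | 33.5 | 0.5 | 58.3 |
| birch | 10.0 | 7.0 | 49.4 | 0 | 43.5 |
| birch | 20.0 | 7.6 | 51.9 | 0 | 40.2 |
| birch | 30.0 | 7.5 | 51.8 | 1.3 | 40.5 |
| birch | 40.0 | 7.6 | 52.6 | 0 | 40.4 |
| birch | 60.0 | 7.9 | 52.3 | 0.6 | 40.0 |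
| larch | 10.0 | 12.9 | 49.8 | 1.0 | 35.5 |
| larch | 25.0 | 14.3 | 68.6 | 0.4 | 17.7 |
| larch | 50.0 | 15.1 | 71.5 | 0 | 13.5 |
| larch | 80.0 | 14.8 | 71.6 | 0 | 12.4 |
| larch | 120 | 15.9 | 71.6 | 0.6 | 13.7 |

(scatter of a reading: 0.5 percentage points)

- the numbers in the tables scatter with a standard deviation of 0.5 percentage points

- which of these there is most of at the end, counted by the starting material in it, teal (product / catalyst intermediate A / catalyst intermediate B / starting material)
- which of these there is most of at the end, counted by the starting material in it, red (product / catalyst intermediate A / catalyst intermediate B / starting material)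
- the largest of these amounts at the end, in percent of the starting material charged, teal
- the largest of these amounts at the end, in percent of the starting material charged, red

**Reading the stops.** Each run stands still with starting material present and catalyst intermediate A, the resting state, level with the loading. Maple ends with 36.4% product from 0.74 equiv of coupling partner. So the partner is read as draining two ways: through the catalyst, at a rate proportional to c(coupling partner) and c(catalyst intermediate A), and by a catalyst-free loss proportional to c(coupling partner). Their ratio then stays constant through a run.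

**Capture number.** Take product made per partner lost, divided by the loading. Maple reads 13.3 and larch 12.4, despite different loadings. This ratio is the capture number, taken from maple at 98 °C. Birch, at 114 °C, reads a lower 6.09.

**The bracket.** Teal and red lie between those temperatures. Maple's number gives an estimated ceiling on product of 54.1%, and birch's gives an estimated floor of 33.8%. With catalyst intermediate A at the loading, starting material then spans 38.6% to 58.9%. My own tightening interpolates the logarithm of the capture number linearly in temperature. Teal gets 12.0, so product 51.4% and starting material 41.3%. Red gets 7.40, so product 38.6% and starting material 54.1%. Product thus leads in teal, starting material in red.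

**The forecast.** It names starting material at 55% (53% to 57%) for teal and product at 47.5% (45% to 50%) for red, saying “I attribute the rise to temperature”. Its teal value, for starting material, lies inside that species' span, and its red value, for product, lies inside the product span. But the leaders are the reverse of my reckoning.

**The result.** Teal ends with product leading at 50.2%; red ends with starting material leading at 53.6%.

    starting material + free catalyst → catalyst intermediate A (k = 140 L mol⁻¹ min⁻¹, Ea = 69.0 kJ mol⁻¹)
    coupling partner + catalyst intermediate A ⇌ catalyst intermediate B (K = 6.70 L mol⁻¹, k = 4.30 L mol⁻¹ min⁻¹, Ea = 54.0 kJ mol⁻¹, ΔH = −19.0 kJ mol⁻¹)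
    catalyst intermediate B → free catalyst + product (k = 3.30 min⁻¹, Ea = 97.0 kJ mol⁻¹)
    coupling partner → decomposed reagent (k = 0.0540 min⁻¹, Ea = 112 kJ mol⁻¹)
    free catalyst + added ligand ⇌ idle complex (K = 160 L mol⁻¹, k = 13.0 L mol⁻¹ min⁻¹, Ea = 69.0 kJ mol⁻¹, ΔH = −59.0 kJ mol⁻¹)
    (constants at 100 °C)

**Why red stalls.** Without the conversion of coupling partner into decomposed reagent, starting material in red falls from 53.6% to 0%. The results give capture numbers of 11.5 for teal and 7.56 for red. For teal's neighbour at 125 °C, the same interpolation carried onward gives 3.56, so product 22.7%. That neighbour ends with 25.2% product.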